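**Strategy.** Everything rests on the 1,2-dioxane ring O1–O2–C3–C4–C5–C6 (C3 carries the propanoate, C6 the methyl). The exocyclic C3–C2 bond is cut to a cyclic peroxycarbenium ion and a chiral propionate enolate. The 3-methoxy-1,2-dioxane is traced to a five-membered 1,2-dioxolan-3-ol (O1, O2, C4, C5, C6) whose quaternary C6–O1 centre comes from a chiral oxetane opened by H2O2 with inversion. The key step inserts C3 between O2 and C4: Wittig methoxymethylenation of the peroxy-hemiacetal and acid recyclisation enlarge the dioxolane to the dioxane, reduce C4 to CH2 and move the acetal function to C3. It exploits that C3, flanked by O2 and C2, is the only ring carbon at the aldehyde oxidation level.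

Key step: step 11

Abbreviation used in names: D = (1R,4aR,8aR)-2,5,5,8a-tetramethyl-1,4,4a,5,6,7,8,8a-octahydronaphthalen-1-yl (the decalin unit of the target, enantiomeric to the natural drimenyl ring).

Remark 1: lipase PS is assumed to acylate the (1S,4aS,8aS)-enantiomer of drimenol faster, as with related β-branched cyclogeranyl-type alcohols; if the preference is reversed, the (1R)-acetate is collected and saponified.

Remark 2: the (R)-BINOL-derived La–Li3 catalyst is written in step 6; the enantiomer actually used is the one that transfers CH2 to the ketone face leading to the (2R)-oxetane.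

**Step 1**
Reactants: 1 (2E,6E)-farnesol
Product: 2 rac-drimenol (racemic D-CH2OH, relative configuration as in D)
Conditions: FSO3H, i-PrNO2, −78 °C; then Et3N
Reagents that add atoms: none
Why: Brønsted-superacid cation–olefin bicyclisation through a chair–chair polyene conformation should give the trans-decalin with equatorial CH2OH (relative configuration at C5, C9, C10 set together), the protonated hydroxyl keeping the 2,3-alkene a pure terminator and proton loss from C7 giving the Δ7 alkene.

**Step 2**
Reactants: 2 rac-drimenol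
Product: 3 (+)-drimenol, D-CH2OH
Conditions: lipase PS (Burkholderia cepacia, immobilised), vinyl acetate, t-BuOMe, 25 °C, stopped just past half conversion; chromatography
Reagents that add atoms: none
Why: lipase-catalysed enantioselective transesterification (kinetic resolution) of a primary alcohol with a β-stereocentre should acetylate the (1S) enantiomer and leave the (1R,4aR,8aR) alcohol, which fixes the absolute configuration of the decalin.

**Step 3**
Reactants: 3 (+)-drimenol
Product: 4 D-CHO [(1R,4aR,8aR)-drim-7-en-11-al]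
Conditions: Dess–Martin periodinane, NaHCO3, CH2Cl2, 0 °C
Reagents that add atoms: none
Why: Dess–Martin oxidation under buffered, base-free conditions should give the β,γ-unsaturated aldehyde without epimerisation at C9 or migration of the Δ7 alkene into conjugation.

**Step 4**
Reactants: 4 D-CHO
Product: 5 (3E)-4-D-but-3-en-2-one
Conditions: Ph3P=CHC(O)CH3, toluene, 90 °C
Reagents that add atoms: 1-(triphenylphosphoranylidene)propan-2-one, CC(=O)C=P(c1ccccc1)(c1ccccc1)c1ccccc1
Why: Wittig olefination with a stabilised ylide is E-selective and neutral, so the α-stereocentre of the hindered aldehyde should survive.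

**Step 5**
Reactants: 5 (3E)-4-D-but-3-en-2-one
Product: 6 4-D-butan-2-one
Conditions: H2 (1 atm), RhCl(PPh3)3 (cat.), benzene, 25 °C
Reagents that add atoms: none
Why: homogeneous Rh-catalysed hydrogenation should reduce the 1,2-disubstituted enone C=C and leave the hindered trisubstituted Δ7 alkene and the ketone untouched.

**Step 6**
Reactants: 6 4-D-butan-2-one
Product: 8 (2R)-2-methyl-2-(2-D-ethyl)oxetane, via epoxide 7 (not isolated)
Conditions: CH2=S(O)Me2 (2.5 equiv, preformed THF solution), La–Li3–tris[(R)-binaphthoxide] (5 mol %), (2,4,6-(MeO)3C6H2)3P=O (5 mol %), MS 5 Å, THF, 25 → 45 °C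
Reagents that add atoms: dimethylsulfoxonium methylide, [CH2-][S+](C)(C)=O
Why: catalytic enantioselective Corey–Chaykovsky methylene transfer to the methyl ketone (catalyst distinguishes CH3 from CH2R) sets the quaternary C–O centre, and a second ylide equivalent opens the epoxide at CH2 and closes the oxetane (4-exo-tet) without touching that C–O bond.

**Step 7**
Reactants: 8 (2R)-2-methyl-2-(2-D-ethyl)oxetane
Product: 9 (3S)-3-hydroperoxy-3-methyl-5-D-pentan-1-ol
Conditions: H2O2 (anhydrous, in Et2O), TMSOTf (0.2 equiv), Et2O, −78 → −20 °C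
Reagents that add atoms: hydrogen peroxide, OO
Why: Lewis-acid-activated, strain-driven SN2-type opening of a 2,2-dialkyloxetane by H2O2 occurs at the tertiary carbon with inversion, which should install the C6–O1 bond of the target in its final (S) configuration.

**Step 8**
Reactants: 9 (3S)-3-hydroperoxy-3-methyl-5-D-pentan-1-ol
Product: 10 (3S)-3-[(2-methoxypropan-2-yl)peroxy]-3-methyl-5-D-pentan-1-ol
Conditions: 2-methoxypropene (1.1 equiv), PPTS (cat.), CH2Cl2, 0 °C
Reagents that add atoms: 2-methoxypropene, COC(C)=C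
Why: acid-catalysed addition to the enol ether (peroxyketal formation) should take place on the more acidic, α-effect hydroperoxide faster than on the primary alcohol, masking OOH for the oxidation.

**Step 9**
Reactants: 10 (3S)-3-[(2-methoxypropan-2-yl)peroxy]-3-methyl-5-D-pentan-1-ol
Product: 11 (3S)-3-[(2-methoxypropan-2-yl)peroxy]-3-methyl-5-D-pentanal
Conditions: Dess–Martin periodinane, pyridine, CH2Cl2, 0 °C
Reagents that add atoms: none
Why: Dess–Martin oxidation of the primary alcohol under buffered conditions should spare the acid-labile dialkyl peroxyketal and the remote alkene.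

**Step 10**
Reactants: 11 (3S)-3-[(2-methoxypropan-2-yl)peroxy]-3-methyl-5-D-pentanal
Product: 13 (5S)-5-methyl-5-(2-D-ethyl)-1,2-dioxolan-3-ol (both C3 epimers), via hydroperoxy aldehyde 12 (not isolated)
Conditions: AcOH–THF–H2O, 25 °C
Reagents that add atoms: none
Why: mild acid hydrolysis of the peroxyketal frees the hydroperoxide, which should add to the β-aldehyde (5-exo-trig hemiacetalisation) to give the cyclic peroxy-hemiacetal with the quaternary centre unchanged.

**Step 11**
Reactants: 13 (5S)-5-methyl-5-(2-D-ethyl)-1,2-dioxolan-3-ol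
Product: 15 (6S)-3-methoxy-6-methyl-6-(2-D-ethyl)-1,2-dioxane (both C3 epimers), via enol ether hydroperoxide 14 (not isolated)
Conditions: MeOCH2PPh3Cl, KHMDS (3 equiv each), THF, −78 → 0 °C; then camphorsulfonic acid (excess over base), CH2Cl2, 0 °C
Reagents that add atoms: (methoxymethylene)triphenylphosphorane, COC=P(c1ccccc1)(c1ccccc1)c1ccccc1
Why: Proposed new method: the peroxy-hemiacetal is in ring–chain equilibrium with its 3-hydroperoxy aldehyde, which as the potassium peroxide salt (O–O not electrophilic, no leaving group for β-elimination) should undergo Wittig methoxymethylenation to enol ether 14; acid then protonates C4 and the tertiary hydroperoxide adds to the methoxy-oxocarbenium carbon C3. The closest known reaction types are the one-carbon homologation of lactols by methoxymethylene Wittig reaction with acid recyclisation, and the acid-catalysed addition of hydroperoxides to enol ethers. The dioxane closes by 6-exo attack of O2 on the C3=O+ bond (6-endo with respect to the former enol ether C=C), so the five-membered ring O1–O2–C4–C5–C6 becomes the six-membered ring O1–O2–C3–C4–C5–C6. The new centre C3 is an anomeric peroxyacetal carbon formed without control, which is harmless because it is planarised in step 12; the C6–O1 bond is never broken, so C6 stays (S). The step needs chemoselective olefination next to O–O, secured by low temperature and by excess ylide keeping the hydroperoxide deprotonated, and Markovnikov protonation of the enol ether, which allows ring closure only at C3.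

**Step 12**
Reactants: 15 (6S)-3-methoxy-6-methyl-6-(2-D-ethyl)-1,2-dioxane; 16 (4R)-4-benzyl-3-propanoyl-1,3-thiazolidine-2-thione
Product: 17 (4R)-4-benzyl-3-{(2S)-2-[(3S,6S)-6-methyl-6-(2-D-ethyl)-1,2-dioxan-3-yl]propanoyl}-1,3-thiazolidine-2-thione
Conditions: 16, TiCl4, i-Pr2NEt, CH2Cl2, −78 °C; then 15, SnCl4, −78 → −40 °C
Reagents that add atoms: none
Why: Lewis-acid ionisation of the exocyclic C3–OMe bond gives the cyclic peroxycarbenium ion, which the chelated chlorotitanium (Z)-enolate should attack on its face anti to the benzyl group (C2 = S) through an open antiperiplanar transition state giving the 2,3-anti adduct (C3 = S), the C6 quaternary centre exerting no ring bias (auxiliary-controlled enolate addition to an oxocarbenium-type ion, substitution of an alkoxy-1,2-dioxane).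

**Step 13**
Reactants: 17 (4R)-4-benzyl-3-{(2S)-2-[(3S,6S)-6-methyl-6-(2-D-ethyl)-1,2-dioxan-3-yl]propanoyl}-1,3-thiazolidine-2-thione
Product: 18 methyl (2S)-2-[(3S,6S)-6-methyl-6-(2-D-ethyl)-1,2-dioxan-3-yl]propanoate (target)
Conditions: MeOH, imidazole, CH2Cl2, 25 °C
Reagents that add atoms: methanol, CO
Why: methanolysis of the activated N-acyl thiazolidinethione (acyl transfer under near-neutral nucleophilic catalysis) should release the methyl ester without enolisation, so C2 is not epimerised and the β-peroxide is not eliminated.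

**Compound list**

1 | (2E,6E)-farnesol | OC/C=C(C)/CC/C=C(C)/CCC=C(C)C | starting material
2 | rac-drimenol (racemate, both enantiomers written) | OC[C@@H]1C(C)=CC[C@@H]2C(C)(C)CCC[C@@]12C.OC[C@H]1C(C)=CC[C@H]2C(C)(C)CCC[C@]12C | intermediate
3 | (+)-drimenol, D-CH2OH | OC[C@@H]1C(C)=CC[C@@H]2C(C)(C)CCC[C@@]12C | intermediate
4 | D-CHO, (1R,4aR,8aR)-drim-7-en-11-al | O=C[C@@H]1C(C)=CC[C@@H]2C(C)(C)CCC[C@@]12C | intermediate
5 | (3E)-4-D-but-3-en-2-one | CC(=O)/C=C/[C@@H]1C(C)=CC[C@@H]2C(C)(C)CCC[C@@]12C | intermediate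
6 | 4-D-butan-2-one | CC(=O)CC[C@@H]1C(C)=CC[C@@H]2C(C)(C)CCC[C@@]12C | intermediate
7 | (2R)-2-methyl-2-(2-D-ethyl)oxirane (not isolated) | C[C@@]1(CC[C@@H]2C(C)=CC[C@@H]3C(C)(C)CCC[C@@]23C)CO1 | intermediate
8 | (2R)-2-methyl-2-(2-D-ethyl)oxetane | C[C@@]1(CC[C@@H]2C(C)=CC[C@@H]3C(C)(C)CCC[C@@]23C)CCO1 | intermediate
9 | (3S)-3-hydroperoxy-3-methyl-5-D-pentan-1-ol | C[C@](CC[C@@H]1C(C)=CC[C@@H]2C(C)(C)CCC[C@@]12C)(CCO)OO | intermediate
10 | (3S)-3-[(2-methoxypropan-2-yl)peroxy]-3-methyl-5-D-pentan-1-ol | C[C@](CC[C@@H]1C(C)=CC[C@@H]2C(C)(C)CCC[C@@]12C)(CCO)OOC(C)(C)OC | intermediate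
11 | (3S)-3-[(2-methoxypropan-2-yl)peroxy]-3-methyl-5-D-pentanal | C[C@](CC[C@@H]1C(C)=CC[C@@H]2C(C)(C)CCC[C@@]12C)(CC=O)OOC(C)(C)OC | intermediate
12 | (3S)-3-hydroperoxy-3-methyl-5-D-pentanal (not isolated) | C[C@](CC[C@@H]1C(C)=CC[C@@H]2C(C)(C)CCC[C@@]12C)(CC=O)OO | intermediate
13 | (5S)-5-methyl-5-(2-D-ethyl)-1,2-dioxolan-3-ol (C3 epimers) | C[C@]1(CC[C@@H]2C(C)=CC[C@@H]3C(C)(C)CCC[C@@]23C)CC(O)OO1 | intermediate
14 | (4S)-4-hydroperoxy-1-methoxy-4-methyl-6-D-hex-1-ene (E/Z, not isolated) | C[C@](CC[C@@H]1C(C)=CC[C@@H]2C(C)(C)CCC[C@@]12C)(CC=COC)OO | intermediate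
15 | (6S)-3-methoxy-6-methyl-6-(2-D-ethyl)-1,2-dioxane (C3 epimers) | COC1CC[C@](C)(CC[C@@H]2C(C)=CC[C@@H]3C(C)(C)CCC[C@@]23C)OO1 | intermediate
16 | (4R)-4-benzyl-3-propanoyl-1,3-thiazolidine-2-thione | CCC(=O)N1C(=S)SC[C@H]1Cc1ccccc1 | starting material
17 | (4R)-4-benzyl-3-{(2S)-2-[(3S,6S)-6-methyl-6-(2-D-ethyl)-1,2-dioxan-3-yl]propanoyl}-1,3-thiazolidine-2-thione | O=C([C@@H](C)[C@@H]1CC[C@](C)(CC[C@@H]2C(C)=CC[C@@H]3C(C)(C)CCC[C@@]23C)OO1)N1C(=S)SC[C@H]1Cc1ccccc1 | intermediate
18 | methyl (2S)-2-[(3S,6S)-6-methyl-6-(2-D-ethyl)-1,2-dioxan-3-yl]propanoate | COC(=O)[C@@H](C)[C@@H]1CC[C@](C)(CC[C@@H]2C(C)=CC[C@@H]3C(C)(C)CCC[C@@]23C)OO1 | target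

**Count.** Total steps: 13. Longest linear sequence: 13 steps (1 → 18); 16 enters at step 12.

**Steps most likely to fail**

1. Step 11 (Proposed new method). The basic ylide may attack or reduce the peroxide, or the peroxy-hemiacetal salt may not open, so that homologation stalls or the O–O bond is lost. The fallback uses known steps and sets out from 11, before the hydroperoxide is unmasked. Wittig methoxymethylenation of the peroxyketal-protected aldehyde 11 (Ph3P=CHOMe, THF, −78 °C) should give the enol ether (4S)-1-methoxy-4-[(2-methoxypropan-2-yl)peroxy]-4-methyl-6-D-hex-1-ene F1. PPTS in CH2Cl2–MeOH then removes the peroxyketal and closes the freed hydroperoxide onto the protonated enol ether, which comes back to the route at 15 (no dioxolane is formed on this path).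

2. Step 12. Simple diastereoselection at the peroxycarbenium carbon may be poor, or the ring C3–O2 bond may ionise instead of the exocyclic C–OMe bond, leading to ring-opened ethers. The fallback sets out from 15. Aqueous trifluoroacetic acid in THF hydrolyses the acetal to (6S)-6-methyl-6-(2-D-ethyl)-1,2-dioxan-3-ol F2. Its open hydroperoxy-aldehyde form is olefinated with methyl 2-(triphenylphosphoranylidene)propanoate to methyl (2E,6R)-6-hydroperoxy-2,6-dimethyl-8-D-oct-2-enoate F3. Et2NH in CF3CH2OH closes the ring by 6-exo oxa-Michael addition of the hydroperoxide. This should give 18 together with its C2/C3 stereoisomers, from which 18 is separated by HPLC, so the fallback comes back at 18.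

3. Step 7. The tertiary C–O bond may ionise ahead of nucleophilic attack (erosion of configuration at C6), or the opening may be slow and give oligomers. The fallback sets out from 6 and comes back at 15. The ylide reaction is stopped at the epoxide 7 (one ylide equivalent, 25 °C), which is isolated. Ethereal H2O2 with catalytic phosphomolybdic acid opens 7 at the tertiary carbon with inversion to (2S)-2-hydroperoxy-2-methyl-4-D-butan-1-ol F4. 2-Methoxypropene/PPTS gives (2S)-2-[(2-methoxypropan-2-yl)peroxy]-2-methyl-4-D-butan-1-ol F5, and Dess–Martin oxidation gives (2S)-2-[(2-methoxypropan-2-yl)peroxy]-2-methyl-4-D-butanal F6. Wittig reaction with (1,3-dioxolan-2-ylmethylene)triphenylphosphorane gives 2-{(3S)-3-[(2-methoxypropan-2-yl)peroxy]-3-methyl-5-D-pent-1-enyl}-1,3-dioxolane F7. Diimide (potassium azodicarboxylate, AcOH) reduces only the disubstituted alkene to 2-{(3S)-3-[(2-methoxypropan-2-yl)peroxy]-3-methyl-5-D-pentyl}-1,3-dioxolane F8. PPTS in MeOH removes the peroxyketal and transacetalises to 15.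

**Further compounds**

F1 | step 11 | (4S)-1-methoxy-4-[(2-methoxypropan-2-yl)peroxy]-4-methyl-6-D-hex-1-ene | C[C@](CC[C@@H]1C(C)=CC[C@@H]2C(C)(C)CCC[C@@]12C)(CC=COC)OOC(C)(C)OC
F2 | step 12 | (6S)-6-methyl-6-(2-D-ethyl)-1,2-dioxan-3-ol | OC1CC[C@](C)(CC[C@@H]2C(C)=CC[C@@H]3C(C)(C)CCC[C@@]23C)OO1
F3 | step 12 | methyl (2E,6R)-6-hydroperoxy-2,6-dimethyl-8-D-oct-2-enoate | COC(=O)/C(C)=C/CC[C@](C)(CC[C@@H]1C(C)=CC[C@@H]2C(C)(C)CCC[C@@]12C)OO
F4 | step 7 | (2S)-2-hydroperoxy-2-methyl-4-D-butan-1-ol | C[C@](CC[C@@H]1C(C)=CC[C@@H]2C(C)(C)CCC[C@@]12C)(CO)OO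
F5 | step 7 | (2S)-2-[(2-methoxypropan-2-yl)peroxy]-2-methyl-4-D-butan-1-ol | C[C@](CC[C@@H]1C(C)=CC[C@@H]2C(C)(C)CCC[C@@]12C)(CO)OOC(C)(C)OC
F6 | step 7 | (2S)-2-[(2-methoxypropan-2-yl)peroxy]-2-methyl-4-D-butanal | C[C@](CC[C@@H]1C(C)=CC[C@@H]2C(C)(C)CCC[C@@]12C)(C=O)OOC(C)(C)OC
F7 | step 7 | 2-{(3S)-3-[(2-methoxypropan-2-yl)peroxy]-3-methyl-5-D-pent-1-enyl}-1,3-dioxolane | C[C@](CC[C@@H]1C(C)=CC[C@@H]2C(C)(C)CCC[C@@]12C)(C=CC1OCCO1)OOC(C)(C)OC
F8 | step 7 | 2-{(3S)-3-[(2-methoxypropan-2-yl)peroxy]-3-methyl-5-D-pentyl}-1,3-dioxolane | C[C@](CC[C@@H]1C(C)=CC[C@@H]2C(C)(C)CCC[C@@]12C)(CCC1OCCO1)OOC(C)(C)OC
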